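Cuts: the acetate C–O bond; then C12–C13 (B-alkyl Suzuki–Miyaura coupling of a C9 vinyl group with an (E)-iodobutenol); then ring A at C1–C2 and C4–C5 in one palladium-catalysed [3+3] annulation; ring B goes back to 2-methylcyclohexenone.
Enabling feature: in ring A (C1, C2, C3, C4, C5, C10) the atoms C1=C10–C5 are an allyl triad ending on the ring-fusion carbon. With C1 at the aldehyde level (gem-diacetate) it can leave twice through π-allylpalladium, so it is a 1,3-dielectrophile. C2–C3–C4 is a 1,3-dinucleophile once C3 is a ketone and C2 carries a tert-butyl ester; both helpers are removed in the two steps that follow.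
Forward order: ring B with C8 and C9, then C1 by formylation, then ring A by the annulation, then removal of the helpers, then the side chain, then the acetate.
Stereochemistry: C8 from a ligand-controlled copper-catalysed conjugate addition; C9 from aldol trapping anti to the C8 methyl; C5 from a ligand-set C1 acetate relayed across the π-allyl unit; C4 in the ring closure; 13E from the alkenyl iodide.

Key step: step 7

Remark: locants are those of the halimane skeleton (ring A: C1–C5 and C10, CH3 and CO2CH3 on C4, double bond C1=C10; ring B: C5–C10, CH3 on C8, CH3 and the chain C11–C15 on C9). The target is 4S,5R,8R,9S,13E: H-5 and the methyl groups on C4, C8 and C9 lie on one face (α), the C4 ester and the C9 chain on the other (β).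

Step 1
Reactants: 1 2-methylcyclohex-2-en-1-one
Product: 3 (2R,3R)-2-(1-hydroxyethyl)-2,3-dimethylcyclohexan-1-one (both carbinol epimers), via dimethylaluminium enolate 2 (not isolated)
Conditions: Me3Al (1.4 equiv), CuTC (CuO2CC4H3S, 2 mol%), BINOL-derived bis(1-phenylethyl)amine phosphoramidite (4 mol%, the antipode that gives 3R), Et2O, −30 °C; then MeCHO, −78 to −30 °C; aq. KNaC4H4O6
Reagents that add atoms: trimethylaluminium, C[Al](C)C; acetaldehyde, CC=O
Why: Copper-catalysed asymmetric conjugate addition, in which the phosphoramidite fixes the face of methyl transfer (C8), followed by aldol trapping of the regiodefined aluminium enolate anti to the new pseudo-axial C8 methyl, should set quaternary C9 with the two methyl groups cis (tandem conjugate addition–aldol reaction).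

Step 2
Reactants: 3 (2R,3R)-2-(1-hydroxyethyl)-2,3-dimethylcyclohexan-1-one
Product: 4 (2S,3R)-2-ethenyl-2,3-dimethylcyclohexan-1-one
Conditions: Burgess reagent (MeO2CN–SO2NEt3 inner salt), toluene, 70 °C
Reagents that add atoms: none
Why: Burgess dehydration (syn elimination through the sulfamate ester) can only take a methyl hydrogen because C9 is quaternary, so both carbinol epimers should give the vinyl group without touching C8 or C9.

Step 3
Reactants: 4 (2S,3R)-2-ethenyl-2,3-dimethylcyclohexan-1-one
Product: 5 (E)-2,4,6-triisopropylbenzenesulfonylhydrazone of 4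
Conditions: 2,4,6-(i-Pr)3C6H2SO2NHNH2, HCl (cat.), MeCN, rt
Reagents that add atoms: 2,4,6-triisopropylbenzenesulfonohydrazide, CC(C)c1cc(C(C)C)c(S(=O)(=O)NN)c(C(C)C)c1
Why: Acid-catalysed condensation gives the arylsulfonylhydrazone needed for the Shapiro reaction, with the N–N bond syn to the only enolisable carbon (C5); no stereocentre is affected.

Step 4
Reactants: 5 (E)-2,4,6-triisopropylbenzenesulfonylhydrazone of 4
Product: 7 (5R,6S)-6-ethenyl-5,6-dimethylcyclohex-1-ene-1-carbaldehyde, via vinyllithium 6 (not isolated)
Conditions: n-BuLi (2.2 equiv), TMEDA, THF–hexane, −78 to 0 °C; DMF, −78 °C to rt; H2O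
Reagents that add atoms: N,N-dimethylformamide, CN(C)C=O
Why: Shapiro reaction: the dianion can form only at C5 (C9 has no hydrogen), loss of sulfinate and N2 gives the C10 vinyllithium with the C5=C10 double bond, and formylation with DMF installs C1.

Step 5
Reactants: 7 (5R,6S)-6-ethenyl-5,6-dimethylcyclohex-1-ene-1-carbaldehyde
Product: 8 [(5R,6S)-6-ethenyl-5,6-dimethylcyclohex-1-en-1-yl]methanediyl diacetate
Conditions: Ac2O, Sc(OTf)3 (1 mol%), MeCN, 0 °C
Reagents that add atoms: acetic anhydride, CC(=O)OC(C)=O
Why: Lewis-acid-catalysed acylal formation turns the aldehyde carbon C1 into an allylic carbon with two diastereotopic acetate leaving groups.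

Step 6
Reactants: 9 methyl 2-methyl-3-oxobutanoate
Product: 11 1-tert-butyl 5-methyl 4-methyl-3-oxopentanedioate (racemic), via sodium lithium dianion 10 (not isolated)
Conditions: NaH, THF, 0 °C; n-BuLi, 0 °C; Boc2O (0.5 equiv), −78 to 0 °C; 1 M HCl
Reagents that add atoms: di-tert-butyl dicarbonate, CC(C)(C)OC(=O)OC(=O)OC(C)(C)C
Why: γ-Acylation of the β-keto ester dianion, whose terminal carbon is the more nucleophilic site, installs the tert-butyl ester that makes the future C2 a soft carbon acid.

Step 7
Reactants: 8 [(5R,6S)-6-ethenyl-5,6-dimethylcyclohex-1-en-1-yl]methanediyl diacetate; 11 1-tert-butyl 5-methyl 4-methyl-3-oxopentanedioate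
Product: 13 bicyclic keto diester (ring A: C4 with CH3 and CO2CH3, C3=O, C2H–CO2C(CH3)3 as either epimer, C1=C10; ring B: C8 CH3, C9 CH3 and vinyl; C4, C5, C8, C9 arranged as in the target), via allylic acetate 12 (not isolated)
Conditions: [Pd(C3H5)Cl]2 (2.5 mol%), DACH-phenyl ligand (N,N′-(trans-cyclohexane-1,2-diyl)bis[2-(diphenylphosphino)benzamide], 7.5 mol%, the antipode chosen for the 1R acetate), DBU (2.2 equiv), CH2Cl2, 0 to 35 °C
Reagents that add atoms: none
Why: Proposed new method: zerovalent palladium ionises one of the two diastereotopic acetates of 8, the DBU enolate of 11 attacks the acetoxy-bearing allyl terminus through its unhindered C2 (bond C1–C2) to give 12, and a second ionisation, anti to the remaining acetate, gives the C1–C10–C5 π-allyl complex with the C2 chain in the anti position (away from quaternary C9), which the tethered C4 enolate attacks at C5 (bond C4–C5) so that the double bond is left at C1=C10. The closest known reaction types are the palladium-catalysed asymmetric allylic alkylation of enal gem-diacetates and the palladium-catalysed annulation of 3-oxoglutarates with allylic bis-electrophiles; their union into a [3+3] closure of a cyclohexene remains to be shown. Ring A closes at the distal terminus of the allyl unit (six-membered ring with the alkene endocyclic, formally 6-endo; attack at C1 would need a cyclobutane). C1 of 12 is set by the ligand (1R wanted) and is relayed to C5 by the two inversions of ionisation and attack, so C4 enters the β face that the acetate left, cis to the C9 vinyl group and trans to the C9 methyl, which makes C5 independent of the weak facial bias of the remote C8 and C9 centres. C4 is set in the same closure: the amidinium enolate, which no metal chelates, is expected to react in its extended (W) form, which puts the ester carbon cis to C2 and hence axial (β) and the methyl equatorial (α). The step needs C2 to react before C4 (C2 is the unsubstituted CH2), carbon attack in place of oxygen attack in the closure (O-allyl products can re-ionise) and closure faster than loss of the π-allyl configuration; the C2 epimers do not matter because that centre is removed in step 8.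

Step 8
Reactants: 13 bicyclic keto diester
Product: 15 bicyclic β,γ-unsaturated keto ester (13 without the C2 ester: C2H2, C3=O, C1=C10), via β-keto acid 14 (not isolated)
Conditions: CF3CO2H–CH2Cl2 (1:4), 0 °C to rt; then toluene, 60 °C
Reagents that add atoms: none
Why: Acidolysis of the tert-butyl ester (the methyl ester stays) and decarboxylation of the β-keto acid through its dienol, protonated at C2 under kinetic control, should leave C1=C10 out of conjugation; the quaternary C4 ester cannot decarboxylate.

Step 9
Reactants: 15 bicyclic β,γ-unsaturated keto ester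
Product: 17 methyl ester with C3 as CH2 (ring A as in the target, vinyl group on C9), via tosylhydrazone 16 (not isolated)
Conditions: TsNHNH2, EtOH, 50 °C; then catecholborane, CHCl3, 0 °C; NaOAc·3H2O, 60 °C
Reagents that add atoms: none
Why: Caglioti-type deoxygenation (tosylhydrazone, hydride addition, loss of sulfinate and N2 from the diazene) under near-neutral conditions should turn C3=O into CH2 without moving the β,γ double bond or touching the ester and vinyl groups.

Step 10
Reactants: 18 but-2-yn-1-ol
Product: 20 (E)-3-iodobut-2-en-1-ol, via alkenylzirconocene 19 (not isolated)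
Conditions: Cp2Zr(H)Cl (2.2 equiv), THF, rt to 45 °C; I2, 0 °C; H2O
Reagents that add atoms: iodine, II
Why: Hydrozirconation–iodination: syn addition of Zr–H, equilibrated by the excess reagent so that zirconium sits on the methyl-bearing carbon, then iodinolysis with retention should give the E alkenyl iodide.

Step 11
Reactants: 17 methyl ester with C3 as CH2 and vinyl on C9; 20 (E)-3-iodobut-2-en-1-ol
Product: 22 15-hydroxy compound (the target without its acetyl group), via B-alkyl-9-BBN 21 (not isolated)
Conditions: 9-BBN, THF, rt to 50 °C; then 20, Pd(dppf)Cl2 (5 mol%), AsPh3, Cs2CO3, DMF–H2O, rt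
Reagents that add atoms: none
Why: Hydroboration with 9-BBN takes only the monosubstituted vinyl group (the trisubstituted C1=C10 alkene and the ester are inert), and the B-alkyl Suzuki–Miyaura coupling joins C12 to C13 with retention of the E geometry.

Step 12
Reactants: 22 15-hydroxy compound
Product: 23 methyl (1S,5S,6R,8aR)-5-[(3E)-5-acetoxy-3-methylpent-3-en-1-yl]-1,5,6-trimethyl-1,2,3,5,6,7,8,8a-octahydronaphthalene-1-carboxylate (target; halimane locants 4S,5R,8R,9S,13E)
Conditions: Ac2O, pyridine, DMAP (cat.), CH2Cl2, 0 °C to rt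
Reagents that add atoms: acetic anhydride, CC(=O)OC(C)=O
Why: DMAP-catalysed acetylation of the primary allylic alcohol; the hindered tertiary methyl ester is inert.

Compound list
1 | 2-methylcyclohex-2-en-1-one | CC1=CCCCC1=O | starting material
2 | dimethylaluminium (3R)-2,3-dimethylcyclohex-1-en-1-olate | C[Al](C)OC1=C(C)[C@H](C)CCC1 | intermediate
3 | (2R,3R)-2-(1-hydroxyethyl)-2,3-dimethylcyclohexan-1-one (both carbinol epimers) | O=C1CCC[C@@H](C)[C@]1(C)C(C)O | intermediate
4 | (2S,3R)-2-ethenyl-2,3-dimethylcyclohexan-1-one | O=C1CCC[C@@H](C)[C@]1(C)C=C | intermediate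
5 | (E)-2,4,6-triisopropylbenzenesulfonylhydrazone of 4 | CC(C)c1cc(C(C)C)c(S(=O)(=O)N/N=C2\CCC[C@@H](C)[C@]2(C)C=C)c(C(C)C)c1 | intermediate
6 | [(5R,6S)-6-ethenyl-5,6-dimethylcyclohex-1-en-1-yl]lithium | [Li]C1=CCC[C@@H](C)[C@]1(C)C=C | intermediate
7 | (5R,6S)-6-ethenyl-5,6-dimethylcyclohex-1-ene-1-carbaldehyde | O=CC1=CCC[C@@H](C)[C@]1(C)C=C | intermediate
8 | [(5R,6S)-6-ethenyl-5,6-dimethylcyclohex-1-en-1-yl]methanediyl diacetate | CC(=O)OC(OC(C)=O)C1=CCC[C@@H](C)[C@]1(C)C=C | intermediate
9 | methyl 2-methyl-3-oxobutanoate | COC(=O)C(C)C(C)=O | starting material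
10 | sodium lithium dianion of 9 | [Na+].[Li+].C=C([O-])C(C)=C([O-])OC | intermediate
11 | 1-tert-butyl 5-methyl 4-methyl-3-oxopentanedioate (racemic) | COC(=O)C(C)C(=O)CC(=O)OC(C)(C)C | intermediate
12 | 1-tert-butyl 5-methyl 2-{(R)-acetoxy[(5R,6S)-6-ethenyl-5,6-dimethylcyclohex-1-en-1-yl]methyl}-4-methyl-3-oxopentanedioate | CC(=O)O[C@H](C(C(=O)OC(C)(C)C)C(=O)C(C)C(=O)OC)C1=CCC[C@@H](C)[C@]1(C)C=C | intermediate
13 | bicyclic keto diester (C4 CH3/CO2CH3, C3=O, C2 CO2C(CH3)3, C1=C10, C9 vinyl) | COC(=O)[C@@]1(C)C(=O)C(C(=O)OC(C)(C)C)C=C2[C@H]1CC[C@@H](C)[C@]2(C)C=C | intermediate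
14 | β-keto acid from 13 (C2 CO2H) | COC(=O)[C@@]1(C)C(=O)C(C(O)=O)C=C2[C@H]1CC[C@@H](C)[C@]2(C)C=C | intermediate
15 | bicyclic β,γ-unsaturated keto ester (C3=O, C2H2) | COC(=O)[C@@]1(C)C(=O)CC=C2[C@H]1CC[C@@H](C)[C@]2(C)C=C | intermediate
16 | tosylhydrazone of 15 | COC(=O)[C@@]1(C)C(=NNS(=O)(=O)c3ccc(C)cc3)CC=C2[C@H]1CC[C@@H](C)[C@]2(C)C=C | intermediate
17 | methyl ester with C3 as CH2 and vinyl on C9 | COC(=O)[C@@]1(C)CCC=C2[C@H]1CC[C@@H](C)[C@]2(C)C=C | intermediate
18 | but-2-yn-1-ol | CC#CCO | starting material
19 | alkenylzirconocene (zirconium on C3 and on oxygen) | C/C(=C\CO[Zr](Cl)(C1C=CC=C1)C1C=CC=C1)[Zr](Cl)(C1C=CC=C1)C1C=CC=C1 | intermediate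
20 | (E)-3-iodobut-2-en-1-ol | OC/C=C(C)/I | intermediate
21 | B-alkyl-9-BBN from 17 (boron on C12) | COC(=O)[C@@]1(C)CCC=C2[C@H]1CC[C@@H](C)[C@]2(C)CCB3C4CCCC3CCC4 | intermediate
22 | 15-hydroxy compound (target without acetyl) | COC(=O)[C@@]1(C)CCC=C2[C@H]1CC[C@@H](C)[C@]2(C)CC/C(C)=C/CO | intermediate
23 | methyl (1S,5S,6R,8aR)-5-[(3E)-5-acetoxy-3-methylpent-3-en-1-yl]-1,5,6-trimethyl-1,2,3,5,6,7,8,8a-octahydronaphthalene-1-carboxylate | COC(=O)[C@@]1(C)CCC=C2[C@H]1CC[C@@H](C)[C@]2(C)CC/C(C)=C/COC(C)=O | target

Total step count: 12. Longest linear sequence: 10 (steps 1–5, 7–9, 11, 12).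

Steps most likely to fail

Step 7. What may go wrong: poor control of C4 in the ring closure if the enolate reacts through its chelate-like (U) geometry, oxygen in place of carbon attack, or slow ionisation of the hindered allylic acetate. The fallback sets out from 7 and comes back at 17, and forms the two bonds in two separate operations by known chemistry. 2-Methyl-γ-butyrolactone is opened with Me3SiI and then MeOH to methyl 4-iodo-2-methylbutanoate F1, and iodine–zinc exchange (Et2Zn, CuI cat.) gives bis(4-methoxy-3-methyl-4-oxobutyl)zinc F2. Addition of F2 to 7 with Ti(OiPr)4 and (1S,2S)-N,N′-bis(trifluoromethanesulfonyl)cyclohexane-1,2-diamine (toluene, −20 °C) should give the 1R hydroxy ester F3 (bond C1–C2). TsOH (cat.) closes it to the 6-alkenyl δ-lactone F4. LiN(SiMe3)2 and Me3SiCl (THF, −78 °C) give the cyclic silyl ketene acetal F5. Its Ireland–Claisen ring contraction (toluene, 105 °C) can pass only through a boat transition state with the ester carbon over C10, which transfers the C1 configuration to C5 and C4 and forms bond C4–C5. The resulting silyl ester F6 is hydrolysed on work-up to acid F7, and Me3SiCHN2 (MeOH–toluene) gives 17.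

Step 1. What may go wrong: sluggish or reversible aldol trapping of the aluminium enolate, with loss of material by retro-aldol reaction and erosion of facial selectivity at C9. The fallback sets out from 1 and comes back at 4. The same conjugate addition is quenched with Me3SiOTf to give silyl enol ether F8. MeLi (THF, 0 °C) regenerates the lithium enolate, and Michael addition to phenyl vinyl sulfoxide gives β-sulfinyl ketone F9. Sulfoxide syn elimination (toluene, 110 °C, CaCO3) gives 4 directly.

Step 9. What may go wrong: incomplete condensation at the neopentyl ketone, or migration of the C1=C10 double bond into conjugation before the reduction. The fallback sets out from 15 and comes back at 17. NaBH4 (MeOH, 0 °C) gives alcohol F10, 1,1′-thiocarbonyldiimidazole (DMAP, toluene, 80 °C) gives imidazolylthiocarbonate F11, and Bu3SnH/AIBN (toluene, 90 °C) removes the oxygen by Barton–McCombie deoxygenation to give 17.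

Further compounds
F1 | step 7 | methyl 4-iodo-2-methylbutanoate | COC(=O)C(C)CCI
F2 | step 7 | bis(4-methoxy-3-methyl-4-oxobutyl)zinc | COC(=O)C(C)CC[Zn]CCC(C)C(=O)OC
F3 | step 7 | methyl (5R)-5-[(5R,6S)-6-ethenyl-5,6-dimethylcyclohex-1-en-1-yl]-5-hydroxy-2-methylpentanoate | COC(=O)C(C)CC[C@@H](O)C1=CCC[C@@H](C)[C@]1(C)C=C
F4 | step 7 | (6R)-6-[(5R,6S)-6-ethenyl-5,6-dimethylcyclohex-1-en-1-yl]-3-methyloxan-2-one | O=C1O[C@H](CCC1C)C2=CCC[C@@H](C)[C@]2(C)C=C
F5 | step 7 | cyclic trimethylsilyl ketene acetal of F4 | C[Si](C)(C)OC1=C(C)CC[C@@H](O1)C2=CCC[C@@H](C)[C@]2(C)C=C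
F6 | step 7 | trimethylsilyl ester of F7 | C[Si](C)(C)OC(=O)[C@@]1(C)CCC=C2[C@H]1CC[C@@H](C)[C@]2(C)C=C
F7 | step 7 | carboxylic acid corresponding to 17 | OC(=O)[C@@]1(C)CCC=C2[C@H]1CC[C@@H](C)[C@]2(C)C=C
F8 | step 1 | trimethyl{[(3R)-2,3-dimethylcyclohex-1-en-1-yl]oxy}silane | C[Si](C)(C)OC1=C(C)[C@H](C)CCC1
F9 | step 1 | (2S,3R)-2,3-dimethyl-2-[2-(phenylsulfinyl)ethyl]cyclohexan-1-one | O=C1CCC[C@@H](C)[C@]1(C)CCS(=O)c1ccccc1
F10 | step 9 | C3 alcohol from 15 | COC(=O)[C@@]1(C)C(O)CC=C2[C@H]1CC[C@@H](C)[C@]2(C)C=C
F11 | step 9 | O-(imidazol-1-ylthiocarbonyl) derivative of F10 | COC(=O)[C@@]1(C)C(OC(=S)n3ccnc3)CC=C2[C@H]1CC[C@@H](C)[C@]2(C)C=C
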